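## Retrosynthetic overview

1. Target 19 ⇒ cut both ArCH2–C3(pyranone) bonds: bis(dimethylaminomethyl) acylphloroglucinol 10 (a twofold ortho-quinone methide precursor) plus two equivalents of pyranone 15.
2. 10 ⇒ Mannich reaction of acylphloroglucinol 9 ⇒ Friedel–Crafts acylation of phloroglucinol 8 with (R)-2-methylbutanoyl chloride 7.
3. (R)-acid 6 ⇒ diimide reduction of (R)-2-methylbut-3-enoic acid 5 ⇒ decarboxylase-mediated desymmetrisation of prochiral malonic acid 4 ⇒ deconjugative methylation of diethyl ethylidenemalonate 1.
4. Pyranone 15 ⇒ lactonisation of triketo ester 14 ⇒ dianion of methyl 3-oxopentanoate 11 plus Weinreb amide 12.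
5. Ring order: the benzene ring is bought as phloroglucinol; the only ring formed is the 2-pyranone (step 9), made before the final double coupling (step 10).

Assumption: wild-type arylmalonate decarboxylase (Bordetella bronchiseptica gene expressed in E. coli, used as cell-free extract) is available and counts as a catalyst, not a starting material.

## Route

Step 1
Reactants: 1 diethyl ethylidenemalonate (diethyl 2-ethylidenepropanedioate)
Product: 3 diethyl 2-ethenyl-2-methylpropanedioate, via lithium dienolate 2 (not isolated)
Conditions: LiN(i-Pr)2 (LDA, 1.1 equiv), THF/DMPU, −78 °C, 1 h; MeI (1.5 equiv), −78 → 0 °C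
Reagents that add atoms: iodomethane, CI
Why: Deconjugative α-alkylation: the hindered amide base removes a γ-proton rather than adding in a conjugate sense, and the dienolate is methylated (SN2) at the doubly stabilised α-carbon, leaving a vinyl group; no stereocentre arises because the two esters are identical.

Step 2
Reactants: 3 diethyl 2-ethenyl-2-methylpropanedioate
Product: 4 2-ethenyl-2-methylpropanedioic acid
Conditions: KOH (4 equiv), EtOH/H2O 1:1, 25–40 °C, 16 h; then cold HCl to pH 1, EtOAc extraction, evaporation below 30 °C
Reagents that add atoms: potassium hydroxide, [K+].[OH-]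
Why: Saponification of both esters; the quaternary malonic acid does not decarboxylate at these temperatures, so the prochiral diacid is isolated intact.

Step 3
Reactants: 4 2-ethenyl-2-methylpropanedioic acid
Product: 5 (2R)-2-methylbut-3-enoic acid
Conditions: decarboxylase (arylmalonate decarboxylase, wild type, cell-free extract), 4 (100 mM) brought to pH 8.0 with NaOH, Tris-HCl buffer (50 mM, pH 8.0), 30 °C, 24 h; then HCl to pH 2, MTBE extraction
Reagents that add atoms: none
Why: Enzymatic desymmetrising decarboxylation: the cofactor-free decarboxylase removes only one of the two enantiotopic carboxylates (the vinyl group stabilises the enediolate as an aryl group would) and its active-site cysteine protonates a single face, setting C2 as (R), typically in ≥98% ee for the wild type.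

Step 4
Reactants: 5 (2R)-2-methylbut-3-enoic acid
Product: 6 (2R)-2-methylbutanoic acid
Conditions: N2H4·H2O (10 equiv), CuSO4 (1 mol %, divalent copper), O2 (balloon), EtOH, 25 °C; HCl work-up, extraction, short-path distillation; ee checked by chiral GC
Reagents that add atoms: none
Why: Diimide reduction (concerted syn transfer of two hydrogens to the unhindered terminal alkene) avoids metal hydrides that could move the double bond into conjugation, so the α-centre is untouched and stays (R) as vinyl becomes ethyl.

Step 5
Reactants: 6 (2R)-2-methylbutanoic acid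
Product: 7 (2R)-2-methylbutanoyl chloride
Conditions: (COCl)2 (1.2 equiv), DMF (cat.), CH2Cl2, 0 → 25 °C, 2 h; volatiles removed cold at moderate vacuum, used crude
Reagents that add atoms: oxalyl chloride, O=C(Cl)C(=O)Cl
Why: Acid chloride formation through the catalytic chloroiminium (Vilsmeier-type) species under base-free conditions, so no ketene forms and the α-centre keeps its configuration.

Step 6
Reactants: 7 (2R)-2-methylbutanoyl chloride; 8 phloroglucinol (benzene-1,3,5-triol, anhydrous)
Product: 9 (2R)-2-methyl-1-(2,4,6-trihydroxyphenyl)butan-1-one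
Conditions: AlCl3 (4 equiv), PhNO2/CH2Cl2, 0 → 25 °C, 16 h; ice/HCl
Reagents that add atoms: none
Why: Friedel–Crafts C-acylation of the very electron-rich triol stops at monoacylation because the acyl group deactivates the ring, and α-branched acid chlorides acylate at or below room temperature without loss of configuration.

Step 7
Reactants: 9 (2R)-2-methyl-1-(2,4,6-trihydroxyphenyl)butan-1-one
Product: 10 (2R)-1-{3,5-bis[(dimethylamino)methyl]-2,4,6-trihydroxyphenyl}-2-methylbutan-1-one
Conditions: CH2(NMe2)2 (2.4 equiv), 1,4-dioxane, 25 °C, 12 h; volatiles removed, solid triturated with Et2O and used promptly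
Reagents that add atoms: bis(dimethylamino)methane, CN(C)CN(C)C
Why: Phenolic Mannich reaction: the acidic acylphloroglucinol protonates the aminal to release the iminium ion, which aminomethylates both remaining ring carbons, so no free ring position is left for phloroglucinol self-coupling later.

Step 8
Reactants: 11 methyl 3-oxopentanoate; 12 N-methoxy-N-methylpropanamide
Product: 14 methyl 4-methyl-3,5-dioxoheptanoate, via dilithium dianion 13 (not isolated)
Conditions: 11, LiN(i-Pr)2 (LDA, 2.2 equiv), THF, −78 → 0 °C; 12 (0.9 equiv), −78 → 0 °C; aq. HCl quench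
Reagents that add atoms: none
Why: γ-Acylation of a β-keto ester dianion (Huckin–Weiler type Claisen acylation): the more reactive γ-carbanion attacks the Weinreb amide, whose chelated tetrahedral adduct prevents over-addition and proton quenching until work-up; the new C4 centre is racemic and becomes sp2 in the next step.

Step 9
Reactants: 14 methyl 4-methyl-3,5-dioxoheptanoate
Product: 15 6-ethyl-4-hydroxy-5-methyl-2H-pyran-2-one
Conditions: DBU (1.5 equiv), toluene, 110 °C, 4 h; HCl work-up, crystallisation
Reagents that add atoms: none
Why: Base-mediated lactonisation of the 3,5-dioxo ester (the enol oxygen of the C5 ketone attacks the ester with loss of methanol) gives the stabilised 4-hydroxy-2-pyranone.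

Step 10
Reactants: 10 (2R)-1-{3,5-bis[(dimethylamino)methyl]-2,4,6-trihydroxyphenyl}-2-methylbutan-1-one; 15 6-ethyl-4-hydroxy-5-methyl-2H-pyran-2-one (3 equiv)
Product: 19 (2R)-1-{3,5-bis[(6-ethyl-4-hydroxy-5-methyl-2-oxo-2H-pyran-3-yl)methyl]-2,4,6-trihydroxyphenyl}-2-methylbutan-1-one (CNP0174567.1), via ortho-quinone methide 16 (not isolated), via mono-adduct Mannich base 17 (not isolated), via second ortho-quinone methide 18 (not isolated)
Conditions: 1,4-dioxane, 90 °C, N2, 6 h; 1 M HCl wash; chromatography, then crystallisation
Reagents that add atoms: none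
Why: Elimination of dimethylamine from each benzylic amine (helped by protonation by the acidic pyranone) gives an ortho-quinone methide that C3 of the 4-hydroxy-2-pyranone captures by Michael addition, twice in succession, under near-neutral conditions that do not epimerise the (R) centre next to the hydrogen-bonded aryl ketone.

## Compound list

1 | diethyl ethylidenemalonate | CC=C(C(=O)OCC)C(=O)OCC | starting material
2 | lithium dienolate of 1 (γ-deprotonated) | [Li+].C=CC(C(=O)OCC)=C([O-])OCC | intermediate
3 | diethyl 2-ethenyl-2-methylpropanedioate | C=CC(C)(C(=O)OCC)C(=O)OCC | intermediate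
4 | 2-ethenyl-2-methylpropanedioic acid (prochiral) | C=CC(C)(C(=O)O)C(=O)O | intermediate
5 | (2R)-2-methylbut-3-enoic acid | C=C[C@@H](C)C(=O)O | intermediate
6 | (2R)-2-methylbutanoic acid | CC[C@@H](C)C(=O)O | intermediate
7 | (2R)-2-methylbutanoyl chloride | CC[C@@H](C)C(=O)Cl | intermediate
8 | phloroglucinol (benzene-1,3,5-triol) | Oc1cc(O)cc(O)c1 | starting material
9 | (2R)-2-methyl-1-(2,4,6-trihydroxyphenyl)butan-1-one | CC[C@@H](C)C(=O)c1c(O)cc(O)cc1O | intermediate
10 | (2R)-1-{3,5-bis[(dimethylamino)methyl]-2,4,6-trihydroxyphenyl}-2-methylbutan-1-one | CC[C@@H](C)C(=O)c1c(O)c(CN(C)C)c(O)c(CN(C)C)c1O | intermediate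
11 | methyl 3-oxopentanoate | CCC(=O)CC(=O)OC | starting material
12 | N-methoxy-N-methylpropanamide | CCC(=O)N(C)OC | starting material
13 | dilithium α,γ-dianion of 11 | [Li+].[Li+].CC=C([O-])C=C([O-])OC | intermediate
14 | methyl 4-methyl-3,5-dioxoheptanoate (racemic at C4, keto/enol mixture) | CCC(=O)C(C)C(=O)CC(=O)OC | intermediate
15 | 6-ethyl-4-hydroxy-5-methyl-2H-pyran-2-one | CCc1oc(=O)cc(O)c1C | intermediate
16 | ortho-quinone methide from 10 (one Me2NH lost; (R) side chain) | CC[C@@H](C)C(=O)C1=C(O)C(=C)C(=O)C(CN(C)C)=C1O | intermediate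
17 | mono-pyranonylmethyl adduct still carrying one CH2NMe2 group; (R) side chain | CC[C@@H](C)C(=O)c1c(O)c(Cc2c(O)c(C)c(CC)oc2=O)c(O)c(CN(C)C)c1O | intermediate
18 | ortho-quinone methide from 17; (R) side chain | CC[C@@H](C)C(=O)C1=C(O)C(=C)C(=O)C(Cc2c(O)c(C)c(CC)oc2=O)=C1O | intermediate
19 | (2R)-1-{3,5-bis[(6-ethyl-4-hydroxy-5-methyl-2-oxo-2H-pyran-3-yl)methyl]-2,4,6-trihydroxyphenyl}-2-methylbutan-1-one | CCc1oc(=O)c(Cc2c(O)c(Cc3c(O)c(C)c(CC)oc3=O)c(O)c(C(=O)[C@H](C)CC)c2O)c(O)c1C | target

## Step count and risks

Total steps: 10. Longest linear sequence: 8 steps (steps 1–7, then step 10); steps 8–9 form the convergent pyranone branch.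

**Step 3 (enzymatic decarboxylation).** The risk is enzyme supply, activity on scale, or an ee below specification. The fallback sets out from compound 4 and comes back at compound 6, leaving out 5. Compound 4 is decarboxylated in refluxing pyridine and the double bond is brought into conjugation with hot aqueous KOH, giving (E)-2-methylbut-2-enoic acid F1 (tiglic acid, which can equally be bought). F1 is hydrogenated with Ru(OAc)2[(R)-H8-BINAP] (0.5 mol %, divalent ruthenium), H2 (2–4 atm), MeOH, 20 °C. This is a carboxylate-directed asymmetric hydrogenation in which the chiral diphosphine complex sets the (R) centre, with about 97% ee expected. The ligand antipode should be confirmed by chiral GC on a test run.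

**Step 6 (Friedel–Crafts acylation).** The risk is partial racemisation through ketene or acylium pathways, or a low yield from O-acylation. The fallback sets out from compounds 7 and 8 and comes back at compound 9. Compound 7 with MeNHOMe·HCl and pyridine in CH2Cl2 at 0 °C gives (2R)-N-methoxy-N,2-dimethylbutanamide F2. Compound 8 with MOMCl and i-Pr2NEt in CH2Cl2 gives 1,3,5-tris(methoxymethoxy)benzene F3. Directed ortho-lithiation of F3 (n-BuLi, THF, 0 °C) gives 2,4,6-tris(methoxymethoxy)phenyllithium F4. F4 adds to F2 at −78 → 0 °C to give (2R)-2-methyl-1-[2,4,6-tris(methoxymethoxy)phenyl]butan-1-one F5 without over-addition. HCl in MeOH at 25–40 °C removes the three acetals and gives 9.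

**Step 10 (double quinone methide coupling).** The risk is incomplete second coupling, or methylene transfer giving the symmetrical bis-pyranone. The fallback reverses the roles of electrophile and nucleophile; it sets out from compounds 9 and 15 (10 is not made) and comes back at compound 19. Compound 15 (2.4 equiv) and Me2N=CH2+ I− (dimethylmethylideneammonium iodide, 2.4 equiv) in CHCl3/MeCN at 25 °C give 3-[(dimethylamino)methyl]-6-ethyl-4-hydroxy-5-methyl-2H-pyran-2-one F6. F6 loses dimethylamine to give 6-ethyl-5-methyl-3-methylidene-2H-pyran-2,4(3H)-dione F7. Compound 9, present in the same flask, adds through its free ring carbons (Michael addition) by way of the mono-adduct 6-ethyl-4-hydroxy-5-methyl-3-{[2,4,6-trihydroxy-3-((2R)-2-methylbutanoyl)phenyl]methyl}-2H-pyran-2-one F8 to give 19.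

## Further compounds

F1 | step 3 | (E)-2-methylbut-2-enoic acid (tiglic acid) | C/C=C(\C)C(=O)O
F2 | step 6 | (2R)-N-methoxy-N,2-dimethylbutanamide | CC[C@@H](C)C(=O)N(C)OC
F3 | step 6 | 1,3,5-tris(methoxymethoxy)benzene | COCOc1cc(OCOC)cc(OCOC)c1
F4 | step 6 | 2,4,6-tris(methoxymethoxy)phenyllithium | [Li]c1c(OCOC)cc(OCOC)cc1OCOC
F5 | step 6 | (2R)-2-methyl-1-[2,4,6-tris(methoxymethoxy)phenyl]butan-1-one | CC[C@@H](C)C(=O)c1c(OCOC)cc(OCOC)cc1OCOC
F6 | step 10 | 3-[(dimethylamino)methyl]-6-ethyl-4-hydroxy-5-methyl-2H-pyran-2-one | CCc1oc(=O)c(CN(C)C)c(O)c1C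
F7 | step 10 | 6-ethyl-5-methyl-3-methylidene-2H-pyran-2,4(3H)-dione | CCC1=C(C)C(=O)C(=C)C(=O)O1
F8 | step 10 | 6-ethyl-4-hydroxy-5-methyl-3-{[2,4,6-trihydroxy-3-((2R)-2-methylbutanoyl)phenyl]methyl}-2H-pyran-2-one | CC[C@@H](C)C(=O)c1c(O)cc(O)c(Cc2c(O)c(C)c(CC)oc2=O)c1O
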